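All runs are calculated for an exercise; scatter was added.

The ratio to carry through this flask is that of the two rates at one moment. If both substrates react by the candidate steps, each step uses the same free catalyst and coupling partner, so these cancel. The rate for the left-handed substrate over that for the right-handed substrate is then s times c(left-handed substrate)/c(right-handed substrate), however the catalyst fares.

all flasks: left-handed substrate 0.13 M; right-handed substrate 0.13 M; free catalyst 0.1 mol%

| run | coupling partner | remark | time |
|---|---|---|---|
| red | 2 equiv (fed, over 2.5 h) | the very flask that is asked about, followed so far |  |
| flask | 2.00 equiv (fed, over 2.5 h) |  | 2.5 d |

red run (percent of the left-handed substrate and right-handed substrate together charged)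

| time / h | left-handed substrate / % | right-handed substrate / % | left-handed product / % |
|---|---|---|---|
| 2.00 | 45.6 | 47.6 | 3.4 |
| 6.00 | 34.3 | 44.1 | 13.1 |
| 12.0 | 30.3 | 39.4 | 21.1 |
| 15.0 | 30.2 | 38.1 | 21.5 |
| 25.0 | 28.6 | 38.7 | 22.4 |

(readings scatter by 1 percentage point)

- free catalyst is single-handed; left-handed substrate and right-handed substrate are mirror images of each other, charged as a racemate, each of them at the stated concentration
- the numbers in the tables scatter with a standard deviation of 1 percentage point
- candidate steps: free catalyst -> spent catalyst; coupling partner + free catalyst + left-handed substrate -> free catalyst + left-handed product; coupling partner + free catalyst + right-handed substrate -> free catalyst + right-handed product; coupling partner -> decomposed reagent; 2 free catalyst <-> resting dimer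
- an excess is below zero if the other one leads

- part of the left-handed substrate and right-handed substrate charged together that has reacted at 2.5 d
- excess of left-handed product over right-handed product in the product at 2.5 d
- excess of right-handed substrate over left-handed substrate among what is left of the two at 2.5 d

You can get s in two ways from the red run at 25.0 h. Counting losses, the left-handed substrate has lost 21.4% and the right-handed 11.3%, a ratio of 1.89. Integrating the rate ratio instead gives the selectivity factor s, the logarithm of the fraction left of the left-handed substrate over that of the right-handed, 2.18, a reading with the scatter of 1 percentage point in it.

The two part, and the count is the one that cheats as a constant. The left-handed substrate falls faster, so the momentary ratio drifts from s at the start to 1.61 at 25.0 h. The count is an average over that drift, lower than s and higher than the final ratio.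

Left-handed product moves from 21.5% to 22.4% between 15.0 h and 25.0 h, so I would carry the last reading forward. That gives c 32.7%, eP 30.9% and eS 15.0%. The forecast, reasoning that “little further change is expected by 60 h”, stands slightly higher at 33.8%, 31% and 15.5%.

The flask gives c 33.8%, eP 33.0% and eS 16.8%.

    free catalyst → spent catalyst (k = 0.00220 /min)
    coupling partner + free catalyst + left-handed substrate → free catalyst + left-handed product (k = 93.0 /M²/min)
    coupling partner + free catalyst + right-handed substrate → free catalyst + right-handed product (k = 40.0 /M²/min)
    coupling partner → decomposed reagent (k = 0.00110 /min)
    2 free catalyst ⇌ resting dimer, settled at all times (K = 2200 /M)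

With 55% of its left-handed substrate left, s puts the right-handed at 76.0%, and the flask holds 77%. In the neighbouring flask with 0.4 mol% of free catalyst, 24% of the left-handed substrate is left at 2.50 d. There s puts the right-handed at 52.0%, against 55% in that flask. The eP of that flask stands at 24.9%.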